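## Retrosynthetic overview

1. Target 14 ⇐ one-pot hydrogenation/hydrogenolysis of macrocyclic acyloin 13, which reduces the C=O, the C–OH, the E-alkene and both benzyl ethers.
2. 13 ⇐ key step: the ring B–ring C ethano bridge is cut between its two benzylic carbons, which are both formyl carbons in dialdehyde 11. An N-heterocyclic carbene turns one of them into an acyl anion equivalent, and the intramolecular benzoin closes the 18-membered ring. This is the only ring formed; rings A–D are bought.
3. 11 ⇐ Ullmann ether (ring D–O–ring C) from aryl bromide 9 and phenol 10; 9 ⇐ Horner–Wadsworth–Emmons olefination (ring D–ring A bridge) of aldehyde 6 with phosphonate 7, then MnO2.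
4. 6 ⇐ SNAr ether (ring A–O–ring B) from fluoroaldehyde 4 and 3-hydroxybenzyl alcohol 5; 4 ⇐ benzylation and ortho-lithiation/formylation of 3-fluoro-4-methoxyphenol 1.

Assumption: the target has no stereocentre and its 18-membered ring is taken as conformationally mobile, so it is one achiral compound and no enantiocontrol is needed; the E-alkene of 8–13 and the racemic carbinol of 13 are both erased in step 8.

Ring letters: ring A = the OMe/OH ring; ring B = the meta-linked ring; ring C = the ring with OH next to a diaryl ether oxygen; ring D = the para-linked ring.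

## Route

Step 1
Reactants: 1 3-fluoro-4-methoxyphenol
Product: 2 4-(benzyloxy)-2-fluoro-1-methoxybenzene
Conditions: BnBr, K2CO3, DMF, rt
Reagents that add atoms: benzyl bromide, BrCc1ccccc1
Why: Williamson ether synthesis; the benzyl ether later directs the lithiation and is removed in the final hydrogenolysis.

Step 2
Reactants: 2 4-(benzyloxy)-2-fluoro-1-methoxybenzene
Product: 4 6-(benzyloxy)-2-fluoro-3-methoxybenzaldehyde, via aryllithium 3 (not isolated)
Conditions: LDA, THF, −78 °C, 1 h; DMF, −78 → 0 °C; aq. HCl
Reagents that add atoms: N,N-dimethylformamide, CN(C)C=O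
Why: Directed ortho-metalation and formylation; the only C–H flanked by both F and OBn is the most acidic, the amide base leaves the benzylic CH2 alone, and −78 °C prevents LiF loss to a benzyne.

Step 3
Reactants: 4 6-(benzyloxy)-2-fluoro-3-methoxybenzaldehyde; 5 3-(hydroxymethyl)phenol
Product: 6 6-(benzyloxy)-2-[3-(hydroxymethyl)phenoxy]-3-methoxybenzaldehyde
Conditions: Cs2CO3, DMSO, 110 °C
Reagents that add atoms: none
Why: Nucleophilic aromatic substitution of the fluoride ortho to the formyl group; under carbonate only the phenol is deprotonated, so the benzylic alcohol stays a spectator.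

Step 4
Reactants: 6 6-(benzyloxy)-2-[3-(hydroxymethyl)phenoxy]-3-methoxybenzaldehyde; 7 diethyl (4-bromobenzyl)phosphonate
Product: 8 {3-[3-(benzyloxy)-2-[(E)-2-(4-bromophenyl)ethenyl]-6-methoxyphenoxy]phenyl}methanol
Conditions: KOtBu (2.2 equiv), THF, 0 °C → rt
Reagents that add atoms: none
Why: Horner–Wadsworth–Emmons olefination; the semi-stabilised benzylic phosphonate anion adds reversibly and gives the E-alkene under thermodynamic control, while the free alcohol is tolerated as its alkoxide and the aryl bromide is inert.

Step 5
Reactants: 8 {3-[3-(benzyloxy)-2-[(E)-2-(4-bromophenyl)ethenyl]-6-methoxyphenoxy]phenyl}methanol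
Product: 9 3-[3-(benzyloxy)-2-[(E)-2-(4-bromophenyl)ethenyl]-6-methoxyphenoxy]benzaldehyde
Conditions: MnO2 (activated, excess), CH2Cl2, rt
Reagents that add atoms: none
Why: Chemoselective benzylic alcohol oxidation that stops at the aldehyde and leaves the stilbene, aryl bromide and benzyl ether untouched.

Step 6
Reactants: 9 3-[3-(benzyloxy)-2-[(E)-2-(4-bromophenyl)ethenyl]-6-methoxyphenoxy]benzaldehyde; 10 4-(benzyloxy)-3-hydroxybenzaldehyde
Product: 11 4-(benzyloxy)-3-{4-[(E)-2-[6-(benzyloxy)-2-(3-formylphenoxy)-3-methoxyphenyl]ethenyl]phenoxy}benzaldehyde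
Conditions: CuI (10 mol %), picolinic acid (20 mol %), K3PO4, DMSO, 90 °C, N2
Reagents that add atoms: none
Why: Ullmann-type copper-catalysed diaryl ether coupling, needed because the aryl bromide is not activated for SNAr; both aldehydes are non-enolisable and survive the mild phosphate base.

Step 7
Reactants: 11 4-(benzyloxy)-3-{4-[(E)-2-[6-(benzyloxy)-2-(3-formylphenoxy)-3-methoxyphenyl]ethenyl]phenoxy}benzaldehyde
Product: 13 macrocyclic acyloin (ring C ketone / ring B carbinol; racemic), via Breslow intermediate 12 (not isolated)
Conditions: 2-(pentafluorophenyl)-6,7-dihydro-5H-pyrrolo[2,1-c][1,2,4]triazol-2-ium tetrafluoroborate (20 mol %), DBU (20 mol %), THF, 2 mM (syringe-pump addition over 12 h), 40 °C, Ar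
Reagents that add atoms: none
Why: Proposed new method: the carbene adds to the electron-rich ring C formyl group and proton transfer gives enaminol 12, an acyl anion equivalent whose carbon attacks the more electrophilic ring B formyl group before the carbene is expelled; every step is reversible, so open-chain oligomers re-open and drain into the entropically favoured 18-membered monomer at high dilution; the opposite donor/acceptor sense would lead to the same bibenzyl after step 8, so there is no regiochemical demand, and the new carbinol centre is formed racemic and later removed; the closest known reaction type is the intermolecular triazolylidene-catalysed cross-benzoin condensation of aromatic aldehydes.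

Step 8
Reactants: 13 macrocyclic acyloin (ring C ketone / ring B carbinol; racemic)
Product: 14 CNP0179896.0 (target)
Conditions: H2 (4 bar), 10% Pd/C, AcOH/EtOAc 1:1, HClO4 (cat.), 40 °C
Reagents that add atoms: none
Why: Catalytic hydrogenation with acid-assisted benzylic hydrogenolysis saturates the alkene, cleaves both benzyl ethers and reduces both the aryl ketone and the benzylic carbinol of the acyloin to CH2, which also removes the only stereocentre so the achiral target results.

## Compound list

1 | 3-fluoro-4-methoxyphenol | COc1ccc(O)cc1F | starting material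
2 | 4-(benzyloxy)-2-fluoro-1-methoxybenzene | COc1ccc(OCc2ccccc2)cc1F | intermediate
3 | aryllithium [6-(benzyloxy)-2-fluoro-3-methoxyphenyl]lithium (not isolated) | COc1ccc(OCc2ccccc2)c([Li])c1F | intermediate
4 | 6-(benzyloxy)-2-fluoro-3-methoxybenzaldehyde | COc1ccc(OCc2ccccc2)c(C=O)c1F | intermediate
5 | 3-(hydroxymethyl)phenol (3-hydroxybenzyl alcohol) | OCc1cccc(O)c1 | starting material
6 | 6-(benzyloxy)-2-[3-(hydroxymethyl)phenoxy]-3-methoxybenzaldehyde | COc1ccc(OCc2ccccc2)c(C=O)c1Oc1cccc(CO)c1 | intermediate
7 | diethyl (4-bromobenzyl)phosphonate | CCOP(=O)(OCC)Cc1ccc(Br)cc1 | starting material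
8 | {3-[3-(benzyloxy)-2-[(E)-2-(4-bromophenyl)ethenyl]-6-methoxyphenoxy]phenyl}methanol | COc1ccc(OCc2ccccc2)c(/C=C/c2ccc(Br)cc2)c1Oc1cccc(CO)c1 | intermediate
9 | 3-[3-(benzyloxy)-2-[(E)-2-(4-bromophenyl)ethenyl]-6-methoxyphenoxy]benzaldehyde | COc1ccc(OCc2ccccc2)c(/C=C/c2ccc(Br)cc2)c1Oc1cccc(C=O)c1 | intermediate
10 | 4-(benzyloxy)-3-hydroxybenzaldehyde | O=Cc1ccc(OCc2ccccc2)c(O)c1 | starting material
11 | 4-(benzyloxy)-3-{4-[(E)-2-[6-(benzyloxy)-2-(3-formylphenoxy)-3-methoxyphenyl]ethenyl]phenoxy}benzaldehyde (seco-dialdehyde) | COc1ccc(OCc2ccccc2)c(/C=C/c2ccc(Oc3cc(C=O)ccc3OCc3ccccc3)cc2)c1Oc1cccc(C=O)c1 | intermediate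
12 | Breslow intermediate: enaminol of the ring C formyl carbon of 11 with the 2-(pentafluorophenyl)pyrrolo-triazolylidene; ring B formyl group still free; enol geometry undefined (not isolated) | COc1ccc(OCc2ccccc2)c(/C=C/c2ccc(Oc3cc(C(O)=C4N(c5c(F)c(F)c(F)c(F)c5F)N=C5CCCN45)ccc3OCc3ccccc3)cc2)c1Oc1cccc(C=O)c1 | intermediate
13 | macrocyclic acyloin, racemic: 18-membered ring closed by a –C(=O)–CH(OH)– bridge with C=O on ring C and CH(OH) on ring B; E-CH=CH bridge between rings D and A; benzyl ethers on rings A and C; OMe on ring A | COc1ccc(OCc2ccccc2)c(/C=C/c2ccc(cc2)Oc2cc(ccc2OCc2ccccc2)C(=O)C(O)c2cccc(c2)O3)c13 | intermediate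
14 | CNP0179896.0: macrocyclic bis(bibenzyl) with two diaryl ethers, OMe and OH on ring A, OH on ring C; achiral | COc1ccc(O)c2c1Oc1cccc(c1)CCc1ccc(O)c(c1)Oc1ccc(cc1)CC2 | target

## Step count and risks

Total steps: 8. Longest linear sequence: 8 (1 → 2 → 4 → 6 → 8 → 9 → 11 → 13 → 14); compounds 5, 7 and 10 are bought.

The three steps most likely to fail, in order of risk:

- **Step 7, the macrocyclic benzoin.** It may give oligomers, or the carbene may be too slow with the electron-rich ring C aldehyde. The fallback sets out from dialdehyde 11 and closes the same carbon–carbon bond by reductive carbonyl coupling. TiCl4/Zn/pyridine in refluxing THF with syringe-pump addition (McMurry coupling through ketyl radical anions, a one-electron polarity reversal of both formyl carbons) gives macrocyclic diene F1. Its new ring B–ring C alkene is expected as a Z/E mixture; the Z isomer is drawn. Neutral hydrogenation (H2, Pd/C, EtOAc/MeOH, rt) then saturates both alkenes and removes both benzyl groups, rejoining the route at target 14.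

- **Step 8, the one-pot deoxygenation.** The less activated ring B carbinol may resist hydrogenolysis, or acid may trigger rearrangement of a diol intermediate. The fallback sets out from acyloin 13 and removes the troublesome oxygen separately. Zn dust in AcOH at 90 °C reductively cleaves the hydroxyl α to the ketone to give macrocyclic deoxybenzoin F2. The remaining para-oxygenated aryl ketone, the alkene and the benzyl ethers are then reduced with H2, Pd/C, AcOH and catalytic HClO4, coming back at target 14.

- **Step 6, the Ullmann etherification.** The phenol is hindered by its ortho benzyloxy group and both partners carry aldehydes. The fallback sets out from bromide 9 and reverses the roles of the coupling partners. Miyaura borylation (Pd(dppf)Cl2, B2pin2, KOAc, dioxane, 85 °C) gives aryl pinacol boronate F3. Oxidative Chan–Lam coupling with phenol 10 (Cu(OAc)2, pyridine, B(OH)3, 4 Å molecular sieves, MeCN, air, 70 °C) then returns to dialdehyde 11.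

## Further compounds

F1 | step 7 | macrocyclic diene: 18-membered ring with a Z-CH=CH bridge between rings C and B and the E-CH=CH bridge between rings D and A; benzyl ethers on rings A and C | COc1ccc(OCc2ccccc2)c(/C=C/c2ccc(cc2)Oc2cc(ccc2OCc2ccccc2)/C=C\c2cccc(c2)O3)c13
F2 | step 8 | macrocyclic deoxybenzoin: as 13 but with CH2 in place of CH(OH) on the ring B side; C=O on ring C | COc1ccc(OCc2ccccc2)c(/C=C/c2ccc(cc2)Oc2cc(ccc2OCc2ccccc2)C(=O)Cc2cccc(c2)O3)c13
F3 | step 6 | 3-[3-(benzyloxy)-6-methoxy-2-[(E)-2-[4-(4,4,5,5-tetramethyl-1,3,2-dioxaborolan-2-yl)phenyl]ethenyl]phenoxy]benzaldehyde | COc1ccc(OCc2ccccc2)c(/C=C/c2ccc(cc2)B2OC(C)(C)C(C)(C)O2)c1Oc1cccc(C=O)c1
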